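**Plan**

1. Numbering is that of germacrane (ring C1–C10, isopropenyl on C7, methyls on C4 and C10). Retrosynthesis first removes the three angelates, the C9 ketone and both oxiranes, leading back to a (1(10)E,4Z)-cyclodecadiene that carries O3, O6, O8 and O9.
2. The ten-membered carbocycle is cut at C3–C4. C3 is a carbinol next to C4 of the cis C4–C5 oxirane, which is the oxide of a Z-trisubstituted olefin, so C4 can be the carbon of a (Z)-alkenyl iodide and C3 an aldehyde (Ni/Cr-mediated closure).
3. The open chain is cut at C9–C10 (alkenyllithium plus Weinreb amide) and at C4=C5 (iodo-ylide olefination). The C6–C7–C8 triad comes from (S)-5-(hydroxymethyl)furan-2(5H)-one.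
4. Forward order: butenolide, lactone triad, 1,3-dioxane over O6/O8 (a temporary ring), C9–C3 arm, Z-iodide, ten-membered ring, then esters and oxiranes.
5. Stereochemistry: C6 from the chiral pool; C7 and C8 on the lactone ring (trans cuprate addition, trans hydroxylation, Mitsunobu inversion); a temporary C9 carbinol (Felkin–Anh) relays to the C1–C10 oxirane and is then oxidised away; C3 by CBS reduction; C4/C5 by C6–OH-directed epoxidation.

Key step: step 17

Remark: Ang = (Z)-2-methylbut-2-enoyl; organometallic intermediates are drawn as monomers; the ring-closure product is carried as a mixture of C3 epimers because that centre is reset two steps later.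

**Route**

Step 1
Reactants: 1 but-3-yn-1-ol
Product: 2 tert-butyl(but-3-yn-1-yloxy)diphenylsilane
Conditions: TBDPSCl, imidazole, CH2Cl2, 0 °C → rt
Reagents that add atoms: tert-butyldiphenylsilyl chloride, CC(C)(C)[Si](Cl)(c1ccccc1)c1ccccc1
Why: Imidazole-promoted silylation of a primary alcohol; no stereocentre is involved.

Step 2
Reactants: 2 tert-butyl(but-3-yn-1-yloxy)diphenylsilane
Product: 4 (E)-tert-butyl[(4-iodo-3-methylbut-3-en-1-yl)oxy]diphenylsilane, via alkenylalane 3 (not isolated)
Conditions: AlMe3, Cp2ZrCl2 (cat.), CH2Cl2, 0 °C → rt; then I2, THF, −30 → 0 °C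
Reagents that add atoms: trimethylaluminium, C[Al](C)C; iodine, II
Why: Negishi carboalumination adds methyl and aluminium syn across the terminal alkyne with methyl on the internal carbon, and iodinolysis with retention should give the E-trisubstituted alkenyl iodide.

Step 3
Reactants: 5 (S)-5-(hydroxymethyl)furan-2(5H)-one
Product: 6 (S)-5-[(tert-butyldimethylsilyloxy)methyl]furan-2(5H)-one
Conditions: TBSCl, imidazole, DMF, 0 °C → rt
Reagents that add atoms: tert-butyldimethylsilyl chloride, CC(C)(C)[Si](C)(C)Cl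
Why: Standard silylation; the C6 stereocentre of the target comes unchanged from the chiral pool.

Step 4
Reactants: 6 (S)-5-[(tert-butyldimethylsilyloxy)methyl]furan-2(5H)-one
Product: 7 (4R,5S)-5-[(tert-butyldimethylsilyloxy)methyl]-4-(prop-1-en-2-yl)dihydrofuran-2(3H)-one
Conditions: CH2=C(CH3)MgBr, CuBr·SMe2 (cat.), THF, −78 → −40 °C; aqueous work-up
Reagents that add atoms: isopropenylmagnesium bromide, C=C(C)[Mg]Br
Why: Copper-catalysed conjugate addition to the butenolide occurs anti to the C5 substituent, so the trans lactone should form and C7 is set.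

Step 5
Reactants: 7 (4R,5S)-5-[(tert-butyldimethylsilyloxy)methyl]-4-(prop-1-en-2-yl)dihydrofuran-2(3H)-one
Product: 8 (3S,4S,5S)-5-[(tert-butyldimethylsilyloxy)methyl]-3-hydroxy-4-(prop-1-en-2-yl)dihydrofuran-2(3H)-one (3-OH trans to isopropenyl)
Conditions: KN(SiMe3)2, THF, −78 °C; 2-(phenylsulfonyl)-3-phenyloxaziridine; then AcOH
Reagents that add atoms: 2-(phenylsulfonyl)-3-phenyloxaziridine, O=S(=O)(c1ccccc1)N1OC1c1ccccc1
Why: Enolate hydroxylation by an N-sulfonyloxaziridine takes place on the face opposite the neighbouring isopropenyl group, giving the 3,4-trans alcohol (C8 deliberately epimeric to the target).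

Step 6
Reactants: 8 (3S,4S,5S)-hydroxy lactone
Product: 9 (3R,4R,5S)-5-[(tert-butyldimethylsilyloxy)methyl]-2-oxo-4-(prop-1-en-2-yl)tetrahydrofuran-3-yl benzoate (3-OBz cis to isopropenyl)
Conditions: PPh3, DIAD, PhCO2H, THF, 0 °C → rt
Reagents that add atoms: benzoic acid, OC(=O)c1ccccc1
Why: Mitsunobu esterification displaces the activated α-hydroxy lactone carbon by SN2 with clean inversion, which should give the 3,4-cis arrangement required at C8.

Step 7
Reactants: 9 (3R,4R,5S)-benzoyloxy lactone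
Product: 10 (2R,3R,4S)-5-(tert-butyldimethylsilyloxy)-2,4-dihydroxy-N-methoxy-N-methyl-3-(prop-1-en-2-yl)pentanamide
Conditions: MeNH(OMe)·HCl, AlMe3 (excess), CH2Cl2, 0 °C → rt; Rochelle salt work-up
Reagents that add atoms: N,O-dimethylhydroxylamine hydrochloride, CNOC.Cl
Why: Aluminium amide aminolysis (Weinreb amide formation) opens the lactone and cleaves the benzoate in one operation without touching a stereocentre, freeing the syn-1,3-diol.

Step 8
Reactants: 10 (2R,3R,4S)-dihydroxy Weinreb amide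
Product: 11 (4R,5R,6S)-6-[(tert-butyldimethylsilyloxy)methyl]-N-methoxy-N,2,2-trimethyl-5-(prop-1-en-2-yl)-1,3-dioxane-4-carboxamide
Conditions: 2-methoxypropene, PPTS (cat.), CH2Cl2, 0 °C
Reagents that add atoms: 2-methoxypropene, COC(C)=C
Why: Fast acid-catalysed acetalisation of the syn-1,3-diol should give the all-equatorial dioxane over O6/O8 before the hydroxy amide can relactonise.

Step 9
Reactants: 11 (4R,5R,6S)-dioxane Weinreb amide; 4 (E)-tert-butyl[(4-iodo-3-methylbut-3-en-1-yl)oxy]diphenylsilane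
Product: 13 (E)-1-[(4R,5R,6S)-6-[(tert-butyldimethylsilyloxy)methyl]-2,2-dimethyl-5-(prop-1-en-2-yl)-1,3-dioxan-4-yl]-5-(tert-butyldiphenylsilyloxy)-2-methylpent-2-en-1-one, via alkenyllithium 12 (not isolated)
Conditions: 4, t-BuLi (2 equiv), Et2O, −78 °C; then 11, −78 → −20 °C; aqueous work-up
Reagents that add atoms: none
Why: Iodine–lithium exchange keeps the olefin geometry, and the chelated tetrahedral adduct of the Weinreb amide stops at single addition, so the E-enone (C9–C10 bond) should result.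

Step 10
Reactants: 13 (E)-enone
Product: 14 (1R,2E)-1-[(4R,5R,6S)-6-[(tert-butyldimethylsilyloxy)methyl]-2,2-dimethyl-5-(prop-1-en-2-yl)-1,3-dioxan-4-yl]-5-(tert-butyldiphenylsilyloxy)-2-methylpent-2-en-1-ol (C9 carbinol, 8,9-syn)
Conditions: LiBH(s-Bu)3 (L-Selectride), THF, −78 °C; aqueous work-up
Reagents that add atoms: none
Why: 1,2-Reduction by the bulky hydride under Felkin–Anh control (C8–O bond anti to the incoming hydride, no chelation) should give the 8,9-syn (9R) alcohol, a temporary stereocentre that later steers the C1–C10 oxirane.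

Step 11
Reactants: 14 (9R)-allylic alcohol
Product: 15 C9 p-methoxybenzyl ether of 14
Conditions: NaH, PMBCl, Bu4NI (cat.), THF/DMF, 0 °C → rt
Reagents that add atoms: 4-methoxybenzyl chloride, COc1ccc(CCl)cc1
Why: Williamson etherification of the secondary alkoxide; both silyl ethers and the acetonide are stable to the base.

Step 12
Reactants: 15 C9 PMB ether
Product: 16 primary C5 alcohol (TBS removed, TBDPS kept)
Conditions: HF·pyridine, pyridine, THF, 0 °C
Reagents that add atoms: none
Why: Buffered HF·pyridine cleaves a primary TBS ether much faster than a primary TBDPS ether, and the acetonide and PMB ether are inert.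

Step 13
Reactants: 16 primary C5 alcohol
Product: 17 C5 aldehyde (dioxane-4-carbaldehyde)
Conditions: Dess–Martin periodinane, pyridine, CH2Cl2, 0 °C → rt
Reagents that add atoms: none
Why: Buffered Dess–Martin oxidation gives the α-alkoxy aldehyde without epimerising C6, whose equatorial position is in any case the stable one.

Step 14
Reactants: 17 C5 aldehyde
Product: 18 (Z)-iodoalkene: 17 with CHO replaced by (Z)-CH=C(CH3)I (iodine cis to C6)
Conditions: [Ph3PCH(I)CH3]I (preformed), NaN(SiMe3)2, THF, −78 °C; then 17, −78 → −20 °C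
Reagents that add atoms: (1-iodoethyl)triphenylphosphonium iodide, CC(I)[P+](c1ccccc1)(c1ccccc1)c1ccccc1.[I-]
Why: Stork–Zhao-type Wittig olefination with the α-iodo ylide is kinetically Z-selective, placing iodine on C4 cis to C6 as the later cis oxirane requires.

Step 15
Reactants: 18 (Z)-iodoalkene
Product: 19 primary C3 alcohol (TBDPS removed)
Conditions: Bu4NF, THF, 0 °C → rt
Reagents that add atoms: none
Why: Fluoride cleavage of the silyl ether; the alkenyl iodide, acetonide and PMB ether are unaffected.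

Step 16
Reactants: 19 primary C3 alcohol
Product: 20 seco-aldehyde (C3 aldehyde, C4 iodide)
Conditions: Dess–Martin periodinane, pyridine, CH2Cl2, 0 °C; used at once
Reagents that add atoms: none
Why: Neutral Dess–Martin oxidation gives the β,γ-unsaturated aldehyde without moving the C1(10) olefin into conjugation.

Step 17
Reactants: 20 seco-aldehyde
Product: 22 bicyclic (1(10)E,4Z)-cyclodecadienols: 3-OH (both C3 epimers), 9-OPMB, O6/O8 acetonide, via alkenylchromium dichloride 21 (not isolated)
Conditions: CrCl2 (excess), NiCl2 (cat.), degassed DMSO/THF, rt, slow addition of 20 to high dilution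
Reagents that add atoms: none
Why: CrCl2 reduces NiCl2 to zerovalent nickel, which inserts into the C4–I bond, and transmetalation gives the configurationally stable (Z)-alkenyl species 21 of trivalent chromium, which adds to the C3 aldehyde (Nozaki–Hiyama–Kishi reaction). The closest known reaction type is the Ni/Cr-mediated closure of medium-ring allylic alcohols from iodoalkene aldehydes. One ring closes, the ten-membered carbocycle C1–C10, by 10-exo-trig attack of C4 on the carbonyl; it is bridged by the dioxane to a bicyclo[7.3.1] frame, and the 2,2-dimethyl-1,3-dioxane can relax to its twist form so that the C5 and C9 arms meet. The only new stereocentre, C3, is set by the conformation of the forming ring (probably alkoxide on the outer face, 3R), and it is not relied on because steps 18 and 19 erase and reset it. The step needs closure to beat oligomerisation, which the cis turn at C4=C5, the rigid E-olefin and high dilution should secure; it needs retention of the Z geometry, which the alkenyl–metal intermediates keep; and it needs chemoselectivity for the aldehyde, which the neutral chromium reagent shows toward the acetal, the ether and the olefins.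

Step 18
Reactants: 22 bicyclic allylic alcohols (C3 epimers)
Product: 23 bicyclic (Z)-enone (C3 ketone)
Conditions: Dess–Martin periodinane, pyridine, CH2Cl2, 0 °C
Reagents that add atoms: none
Why: Oxidation of both epimers converges on one enone under neutral conditions that leave the skipped C1(10) olefin in place.

Step 19
Reactants: 23 bicyclic (Z)-enone
Product: 24 (3S)-allylic alcohol
Conditions: (R)-2-methyl-CBS-oxazaborolidine [(R)-1-methyl-3,3-diphenyltetrahydro-1H,3H-pyrrolo[1,2-c][1,3,2]oxazaborole], catecholborane, toluene, −78 °C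
Reagents that add atoms: none
Why: Corey–Bakshi–Shibata reduction is 1,2-selective and catalyst-controlled, with the α-methylalkenyl group as the large and the C2 methylene as the small substituent, so the (R)-catalyst should give 3S.

Step 20
Reactants: 24 (3S)-allylic alcohol
Product: 25 (3S)-angelate
Conditions: angelic acid, 2,4,6-trichlorobenzoyl chloride, Et3N, toluene, rt; then 24, 80 °C (no DMAP)
Reagents that add atoms: angelic acid, C/C=C(/C)C(=O)O
Why: Yamaguchi-type mixed-anhydride acylation without a nucleophilic catalyst, the conditions under which angelates keep their Z geometry.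

Step 21
Reactants: 25 (3S)-angelate
Product: 26 6,8-diol (acetonide removed)
Conditions: PPTS, MeOH, 40 °C
Reagents that add atoms: none
Why: Acid-catalysed transacetalisation removes the strained bridging dioxane under conditions mild enough for the allylic ester, the PMB ether and the diene.

Step 22
Reactants: 26 6,8-diol
Product: 27 (4S,5R)-4,5-epoxy-6,8-diol
Conditions: VO(acac)2 (cat.), t-BuOOH, CH2Cl2, 0 °C
Reagents that add atoms: tert-butyl hydroperoxide, CC(C)(C)OO
Why: In this hydroxyl-directed epoxidation of a Z-allylic alcohol, C6–H eclipses the olefin (A1,3 strain) and oxygen is delivered syn to O6 (threo), which should give the cis oxirane of the target; the C1(10) olefin has no free allylic hydroxyl and should stay.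

Step 23
Reactants: 27 epoxy diol
Product: 28 3,6,8-tris-angelate 9-PMB ether
Conditions: angelic acid, 2,4,6-trichlorobenzoyl chloride, Et3N, toluene, rt; then 27, 80 °C
Reagents that add atoms: angelic acid, C/C=C(/C)C(=O)O
Why: Double mixed-anhydride acylation of the two secondary hydroxyls, again without a nucleophilic catalyst so that the angelates do not isomerise.

Step 24
Reactants: 28 tris-angelate PMB ether
Product: 29 C9 alcohol
Conditions: DDQ, CH2Cl2/pH 7 buffer, 0 °C
Reagents that add atoms: none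
Why: Oxidative PMB cleavage under neutral buffered conditions should spare the oxirane and the esters and avoid acyl migration from O8.

Step 25
Reactants: 29 C9 alcohol
Product: 30 (1S,10S)-1,10-epoxy C9 alcohol
Conditions: VO(acac)2 (cat.), t-BuOOH, CH2Cl2, 0 °C → rt
Reagents that add atoms: tert-butyl hydroperoxide, CC(C)(C)OO
Why: In this hydroxyl-directed epoxidation of an E-allylic alcohol with A1,2 strain (C10 methyl), the erythro epoxy alcohol is favoured, and the ring reinforces this because C8 lies on the inner face; the (9R) carbinol should therefore give the 1S,10S oxirane.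

Step 26
Reactants: 30 epoxy alcohol
Product: 31 target CNP0154187.3
Conditions: Dess–Martin periodinane, pyridine, CH2Cl2, 0 °C → rt
Reagents that add atoms: none
Why: Neutral oxidation of the epoxy alcohol to the α,β-epoxy ketone, which removes the temporary C9 stereocentre without base that could epimerise C8.

**Compound list**

1 | but-3-yn-1-ol | C#CCCO | starting material
2 | tert-butyl(but-3-yn-1-yloxy)diphenylsilane | C#CCCO[Si](c1ccccc1)(c1ccccc1)C(C)(C)C | intermediate
3 | dimethyl[(E)-4-(tert-butyldiphenylsilyloxy)-2-methylbut-1-enyl]aluminium (not isolated) | C/C(=C\[Al](C)C)CCO[Si](c1ccccc1)(c1ccccc1)C(C)(C)C | intermediate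
4 | (E)-tert-butyl[(4-iodo-3-methylbut-3-en-1-yl)oxy]diphenylsilane | C/C(=C\I)CCO[Si](c1ccccc1)(c1ccccc1)C(C)(C)C | intermediate
5 | (S)-5-(hydroxymethyl)furan-2(5H)-one | C1=CC(=O)O[C@@H]1CO | starting material
6 | (S)-5-[(tert-butyldimethylsilyloxy)methyl]furan-2(5H)-one | C1=CC(=O)O[C@@H]1CO[Si](C)(C)C(C)(C)C | intermediate
7 | (4R,5S)-5-[(tert-butyldimethylsilyloxy)methyl]-4-(prop-1-en-2-yl)dihydrofuran-2(3H)-one | C=C(C)[C@H]1CC(=O)O[C@@H]1CO[Si](C)(C)C(C)(C)C | intermediate
8 | (3S,4S,5S)-5-[(tert-butyldimethylsilyloxy)methyl]-3-hydroxy-4-(prop-1-en-2-yl)dihydrofuran-2(3H)-one | C=C(C)[C@H]1[C@H](O)C(=O)O[C@@H]1CO[Si](C)(C)C(C)(C)C | intermediate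
9 | (3R,4R,5S)-5-[(tert-butyldimethylsilyloxy)methyl]-2-oxo-4-(prop-1-en-2-yl)tetrahydrofuran-3-yl benzoate | C=C(C)[C@H]1[C@@H](OC(=O)c2ccccc2)C(=O)O[C@@H]1CO[Si](C)(C)C(C)(C)C | intermediate
10 | (2R,3R,4S)-5-(tert-butyldimethylsilyloxy)-2,4-dihydroxy-N-methoxy-N-methyl-3-(prop-1-en-2-yl)pentanamide | C=C(C)[C@H]([C@H](O)CO[Si](C)(C)C(C)(C)C)[C@@H](O)C(=O)N(C)OC | intermediate
11 | (4R,5R,6S)-6-[(tert-butyldimethylsilyloxy)methyl]-N-methoxy-N,2,2-trimethyl-5-(prop-1-en-2-yl)-1,3-dioxane-4-carboxamide | C=C(C)[C@@H]1[C@@H](CO[Si](C)(C)C(C)(C)C)OC(C)(C)O[C@H]1C(=O)N(C)OC | intermediate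
12 | (E)-[4-(tert-butyldiphenylsilyloxy)-2-methylbut-1-enyl]lithium (not isolated) | C/C(=C\[Li])CCO[Si](c1ccccc1)(c1ccccc1)C(C)(C)C | intermediate
13 | (E)-1-[(4R,5R,6S)-6-[(tert-butyldimethylsilyloxy)methyl]-2,2-dimethyl-5-(prop-1-en-2-yl)-1,3-dioxan-4-yl]-5-(tert-butyldiphenylsilyloxy)-2-methylpent-2-en-1-one | C=C(C)[C@@H]1[C@@H](CO[Si](C)(C)C(C)(C)C)OC(C)(C)O[C@H]1C(=O)/C(C)=C/CCO[Si](c2ccccc2)(c2ccccc2)C(C)(C)C | intermediate
14 | (1R,2E)-allylic alcohol from 13 (C9 carbinol, 8,9-syn) | C=C(C)[C@@H]1[C@@H](CO[Si](C)(C)C(C)(C)C)OC(C)(C)O[C@H]1[C@H](O)/C(C)=C/CCO[Si](c2ccccc2)(c2ccccc2)C(C)(C)C | intermediate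
15 | C9 p-methoxybenzyl ether of 14 | C=C(C)[C@@H]1[C@@H](CO[Si](C)(C)C(C)(C)C)OC(C)(C)O[C@H]1[C@H](OCc2ccc(OC)cc2)/C(C)=C/CCO[Si](c2ccccc2)(c2ccccc2)C(C)(C)C | intermediate
16 | primary C5 alcohol (15 without TBS) | C=C(C)[C@@H]1[C@@H](CO)OC(C)(C)O[C@H]1[C@H](OCc2ccc(OC)cc2)/C(C)=C/CCO[Si](c2ccccc2)(c2ccccc2)C(C)(C)C | intermediate
17 | C5 aldehyde from 16 | C=C(C)[C@@H]1[C@@H](C=O)OC(C)(C)O[C@H]1[C@H](OCc2ccc(OC)cc2)/C(C)=C/CCO[Si](c2ccccc2)(c2ccccc2)C(C)(C)C | intermediate
18 | (Z)-2-iodoprop-1-enyl compound from 17 (iodine on C4, cis to C6) | C=C(C)[C@@H]1[C@@H](/C=C(C)\I)OC(C)(C)O[C@H]1[C@H](OCc2ccc(OC)cc2)/C(C)=C/CCO[Si](c2ccccc2)(c2ccccc2)C(C)(C)C | intermediate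
19 | primary C3 alcohol (18 without TBDPS) | C=C(C)[C@@H]1[C@@H](/C=C(C)\I)OC(C)(C)O[C@H]1[C@H](OCc2ccc(OC)cc2)/C(C)=C/CCO | intermediate
20 | seco-aldehyde (C3 aldehyde of 19) | C=C(C)[C@@H]1[C@@H](/C=C(C)\I)OC(C)(C)O[C@H]1[C@H](OCc2ccc(OC)cc2)/C(C)=C/CC=O | intermediate
21 | (Z)-alkenylchromium dichloride from 20 (not isolated) | C=C(C)[C@@H]1[C@@H](/C=C(C)\[Cr](Cl)Cl)OC(C)(C)O[C@H]1[C@H](OCc2ccc(OC)cc2)/C(C)=C/CC=O | intermediate
22 | bicyclic (1(10)E,4Z)-cyclodecadien-3-ols, both C3 epimers, 9-OPMB, O6/O8 acetonide | C=C(C)[C@@H]1[C@H]2/C=C(C)\C(O)C/C=C(C)/[C@@H](OCc3ccc(OC)cc3)[C@@H]1OC(C)(C)O2 | intermediate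
23 | bicyclic (Z)-enone (C3 ketone) | C=C(C)[C@@H]1[C@H]2/C=C(C)\C(=O)C/C=C(C)/[C@@H](OCc3ccc(OC)cc3)[C@@H]1OC(C)(C)O2 | intermediate
24 | (3S)-allylic alcohol | C=C(C)[C@@H]1[C@H]2/C=C(C)\[C@@H](O)C/C=C(C)/[C@@H](OCc3ccc(OC)cc3)[C@@H]1OC(C)(C)O2 | intermediate
25 | (3S)-angelate | C=C(C)[C@@H]1[C@H]2/C=C(C)\[C@@H](OC(=O)/C(C)=C\C)C/C=C(C)/[C@@H](OCc3ccc(OC)cc3)[C@@H]1OC(C)(C)O2 | intermediate
26 | 6,8-diol (3-OAng, 9-OPMB, 1(10)E,4Z-diene) | C=C(C)[C@@H]1[C@H](O)/C=C(C)\[C@@H](OC(=O)/C(C)=C\C)C/C=C(C)/[C@@H](OCc2ccc(OC)cc2)[C@@H]1O | intermediate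
27 | (4S,5R)-4,5-epoxy-6,8-diol | C=C(C)[C@@H]1[C@H](O)[C@H]2O[C@@]2(C)[C@@H](OC(=O)/C(C)=C\C)C/C=C(C)/[C@@H](OCc2ccc(OC)cc2)[C@@H]1O | intermediate
28 | 3,6,8-tris-angelate 9-PMB ether | C=C(C)[C@@H]1[C@H](OC(=O)/C(C)=C\C)[C@H]2O[C@@]2(C)[C@@H](OC(=O)/C(C)=C\C)C/C=C(C)/[C@@H](OCc2ccc(OC)cc2)[C@@H]1OC(=O)/C(C)=C\C | intermediate
29 | C9 alcohol (tris-angelate, 4,5-epoxide, 1(10)E-olefin) | C=C(C)[C@@H]1[C@H](OC(=O)/C(C)=C\C)[C@H]2O[C@@]2(C)[C@@H](OC(=O)/C(C)=C\C)C/C=C(C)/[C@@H](O)[C@@H]1OC(=O)/C(C)=C\C | intermediate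
30 | (1S,10S)-1,10-epoxy C9 alcohol | C=C(C)[C@@H]1[C@H](OC(=O)/C(C)=C\C)[C@H]2O[C@@]2(C)[C@@H](OC(=O)/C(C)=C\C)C[C@@H]2O[C@@]2(C)[C@@H](O)[C@@H]1OC(=O)/C(C)=C\C | intermediate
31 | CNP0154187.3 | C=C(C)[C@@H]1[C@H](OC(=O)/C(C)=C\C)[C@H]2O[C@@]2(C)[C@@H](OC(=O)/C(C)=C\C)C[C@@H]2O[C@@]2(C)C(=O)[C@@H]1OC(=O)/C(C)=C\C | target

**Step count and risks**

Total step count: 26. Longest linear sequence: 24 steps (steps 3 to 26, from 5).

Steps most likely to fail:

1. Step 17. Oligomerisation may outrun ring closure because the dioxane must leave its chair to let the two arms meet, and the C1(10) olefin may move into conjugation with the aldehyde before it is trapped. Fallback: set out from 20. Pinnick oxidation (NaClO2, NaH2PO4, 2-methylbut-2-ene, t-BuOH/H2O) should give the seco acid F1. Carbodiimide coupling with N,O-dimethylhydroxylamine should give the Weinreb amide F2. Iodine–lithium exchange (t-BuLi, THF, −100 °C, high dilution) followed by intramolecular acylation (Parham-type anionic cyclisation) should give enone 23 directly, where the route is rejoined.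

2. Step 19. Facial selectivity may be poor because the conformation of the ten-membered ring opposes the catalyst. Fallback: set out from 23 and reduce with the enantiomeric catalyst ((S)-2-methyl-CBS-oxazaborolidine, catecholborane), which then works with the ring bias, to the (3R)-alcohol F3. Mitsunobu esterification with angelic acid (PPh3, DIAD, toluene, 0 °C) inverts C3 and returns to 25.

3. Step 22. Threo selectivity may be low (vanadium responds less to A1,3 strain than to A1,2 strain), the homoallylic C8–OH may direct oxidation of other olefins, or O8 may open the new oxirane. Fallback: set out from 23 and make the (3R)-alcohol F3 as above. With the acetonide still in place, its hydroxyl should lie on the same outer face as O6, and VO(acac)2/t-BuOOH should then give the threo epoxy alcohol F4 with the 4S,5R oxirane. Dess–Martin oxidation gives the epoxy ketone F5. Chelation-controlled reduction with Zn(BH4)2 gives the erythro (3S)-epoxy alcohol F6. Mixed-anhydride angeloylation gives the ester F7, and PPTS/MeOH removes the acetonide to return at 27.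

**Further compounds**

F1 | step 17 | seco acid (CO2H at C3 in place of the CHO of 20) | C=C(C)[C@@H]1[C@@H](/C=C(C)\I)OC(C)(C)O[C@H]1[C@H](OCc2ccc(OC)cc2)/C(C)=C/CC(=O)O
F2 | step 17 | N-methoxy-N-methylamide of F1 | C=C(C)[C@@H]1[C@@H](/C=C(C)\I)OC(C)(C)O[C@H]1[C@H](OCc2ccc(OC)cc2)/C(C)=C/CC(=O)N(C)OC
F3 | step 19 | (3R)-allylic alcohol (C3 epimer of 24) | C=C(C)[C@@H]1[C@H]2/C=C(C)\[C@H](O)C/C=C(C)/[C@@H](OCc3ccc(OC)cc3)[C@@H]1OC(C)(C)O2
F4 | step 22 | (3R,4S,5R)-4,5-epoxy alcohol, acetonide retained | C=C(C)[C@@H]1[C@H]2[C@H]3O[C@@]3(C)[C@H](O)C/C=C(C)/[C@@H](OCc3ccc(OC)cc3)[C@@H]1OC(C)(C)O2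
F5 | step 22 | 4,5-epoxy 3-ketone | C=C(C)[C@@H]1[C@H]2[C@H]3O[C@@]3(C)C(=O)C/C=C(C)/[C@@H](OCc3ccc(OC)cc3)[C@@H]1OC(C)(C)O2
F6 | step 22 | (3S,4S,5R)-4,5-epoxy alcohol | C=C(C)[C@@H]1[C@H]2[C@H]3O[C@@]3(C)[C@@H](O)C/C=C(C)/[C@@H](OCc3ccc(OC)cc3)[C@@H]1OC(C)(C)O2
F7 | step 22 | (3S)-angelate of F6 | C=C(C)[C@@H]1[C@H]2[C@H]3O[C@@]3(C)[C@@H](OC(=O)/C(C)=C\C)C/C=C(C)/[C@@H](OCc3ccc(OC)cc3)[C@@H]1OC(C)(C)O2
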